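## The problem

Target 14 is a (2R,3R)-2,3-dihydrobenzofuran. Ring A (the arene) carries an acetyl group at C5 and a hydroxyl at C6; ring B (the dihydrofuran) carries a 3-acetoxyprop-1-en-2-yl group at C2 and an angelate at C3, cis to each other. The two stereocentres are adjacent, and C3 is benzylic and para to the C6 oxygen, so it ionises easily. A planar C3 can return trans or lose the C2 proton to give an aromatic benzofuran, which erases both centres. C2 can therefore dictate C3 reliably only while both carbons sit in a second small ring, where a cis fusion is the only option. The functional groups are fragile: the angelate isomerises to the tiglate under nucleophilic or strongly basic acylation, a C6 phenoxide expels the benzylic angelate through a para-quinone methide, the allylic acetate can migrate or hydrolyse, and the aryl ketone does not survive hydride unmasked. Two features open a short route. C3 is bonded to C3a, which is para to the C6 hydroxyl and ortho to O1 and hence the most nucleophilic carbon of ring A, so the C3–C3a bond can be made by electrophilic substitution on a purchased resorcinol-type arene. The C3 oxygen and the side-chain carbon that becomes CH2OAc are separated only by C2 and C1', so a carbonyl can tie them into a cis-fused γ-lactone, which maps onto a four-carbon γ-alkoxybutenolide with only the =CH2 carbon missing.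

## Retrosynthesis

**14 to 13, 10 and 9 (acyl groups and masks).** The two esters and the free hydroxy ketone are the most fragile parts, so they are set last. 14 is traced to 13, in which the phenol is a silyl ether and the acetyl group a silyl enol ether; both masks fall in one buffered fluoride treatment, and no acid is needed after the key step. Cutting the C3–O acyl bond of 13 gives alcohol 10 and angelic acid 11, joined through mixed anhydride 12. Removing the acetate gives diol 9. Acetate before angelate is preferred to the reverse order because the primary allylic hydroxyl is the more reactive one and the isomerisable ester then sees only one further step. The forward reactions must acylate a hindered benzylic alcohol without a nucleophilic catalyst and must never generate a free phenoxide.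

**9 to 8 (lactone reduction).** The two hydroxyls of 9 are reconnected through a carbonyl, giving α-methylene lactone 8; the bonds cut are the two C–H bonds of the CH2OH group. This is preferred to building the side chain onto a preformed dihydrobenzofuranol because the lactone has held C2 and C3 cis and delivers one primary and one secondary hydroxyl, already differentiated. The forward step needs a 1,2-selective hydride on an enoate, which is why the ketone must be masked in 8.

**8 to 5 and 4 (methylene carbon and masks).** The C1'=CH2 bond is cut (lactone α-methylenation), giving 5, and the two O–Si bonds are cut, giving hydroxy ketone lactone 4. Bringing this carbon in with the butenolide would require a 3-substituted auxiliary lactone and would slow the conjugate addition. The forward step asks that the lactone enolate be trapped faster than it ejects the β-aryloxy group.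

**4 to 3 (key cut, C3–C3a).** Cutting C3–C3a of 4 gives aryl ether 3, a lactol acetal of a γ-lactone. This cut is preferred to O1–C7a or C2–C1' because it uses the innate nucleophilicity of C3a and needs no activating or leaving group on the arene. The five–five fusion can only be cis, so C2 sets C3. The acetal carbon becomes planar, so its configuration, and that of the auxiliary, need not be controlled. 3 has one ring less and only one stereocentre that matters. The forward reaction must ionise the acylal, direct attack to C3a and not C7, and stop before the benzylic lactone re-ionises and aromatises.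

**3 to 1 and 2 (O1–C2 ether bond).** Cutting the aryl ether bond of 3 gives 2,4-dihydroxyacetophenone 1 and menthyloxybutenolide 2, joined by oxa-Michael addition. Ring A arrives with its full substitution, and the butenolide supplies C2, C3, C1' and the future CH2OAc carbon in the right oxidation states. The forward step must use only the non-chelated hydroxyl of 1 and add anti to the menthyloxy group; this sets the C2 configuration of 14.

## Roads not taken

**Alternative 1:** The cut runs through ring A (C3a–C4 and C5–C6). Diene A2, a 2,3-dihydrofuran with both ring-B stereocentres and a bis(silyloxy)vinyl group, would add to but-3-yn-2-one A3 in a Diels–Alder reaction, and loss of silanol would aromatise the new ring to A1.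
- Merits: the acetyl/hydroxyl pattern follows from the polarity of diene and ynone, so there is no Friedel–Crafts regiochemistry question. The acetyl group arrives unmasked. The benzylic C3–O bond exists before there is an electron-rich arene to ionise it. A1 needs no lactone reduction and hence no ketone mask; in these respects this road is better.
- Weak points: both stereocentres must be built on a non-aromatic ring by a separate multistep sequence. A2 is a ketene acetal conjugated to an enol ether and also a 3-silyloxy-2,3-dihydrofuran, one elimination away from an aromatic furan. Aromatisation of the cycloadduct must expel the ketene-acetal silanol and not the C3 silyloxy group. The three silyl ethers of A1 must then be told apart.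
- Comparison: the chosen plan sets against this a purchased ring A, a single auxiliary-controlled step for C2, a closure that cannot give the trans isomer, and robust intermediates.

**Alternative 2:** The cut is C2–C1'. The dirhodium carbene from diazophosphonoacetate A5 (with Rh2(OAc)4) would insert into the C2–H bond next to O1 and close cis-fused phosphono lactone A4.
- Merits: the step is neutral and catalytic, and cis fusion is again enforced by geometry. The phosphonate allows a Horner–Wadsworth–Emmons methylenation with formaldehyde, which avoids enolate chemistry on a β-aryloxy lactone. This is a real advantage over step 4 of the chosen plan, and A4 would then join the same endgame as 8.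
- Weak points: the C3 carbinol must come from an enantioselective ketone reduction. The ester linking the diazo unit sits on an electron-rich benzylic carbon and can ionise before insertion. The carbene can instead attack the arene, O1 or the silyl ether. The acetyl group is carried as bromide and needs a late cross-coupling, and diazo transfer adds steps.
- Comparison: the chosen plan has the acetyl group in place from the first step, needs no diazo compound, and is several steps shorter; it accepts a Lewis-acid step that A4 avoids.

**Alternative 3:** The cut is O1–C7a. The C2 alkoxide of fluoro triol A7 would displace fluoride para to the acetyl group (nucleophilic aromatic substitution) and close ring B to A6.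
- Merits: C3 is never cationic, so aromatisation is not an issue. Both stereocentres can be set on an open chain by established asymmetric methods. A6 is already at the oxidation level of 9, so neither lactone reduction nor ketone masking is needed and the endgame is shorter than the one chosen.
- Weak points: the ring is activated by a single acetyl group, and the base needed also enolises that acetyl group, which removes the activation and invites aldol condensation. Three hydroxyls compete. The fluoroarene fragment and the 2-(hydroxymethyl)allyl diol must each be built over several steps. The 4-methoxybenzyl group must finally leave under oxidative or acidic conditions beside the benzylic angelate.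
- Comparison: the chosen plan offers a commercial ring A, no strongly basic step on an enolisable aryl ketone, and fewer steps overall; it carries the ionisation risk that this road does not.

Key step: step 2

Remark: butenolide 2 is treated as a purchased reagent (it is a catalogue compound, otherwise available in two steps from furfural and l-menthol).

## Route

Step 1
Reactants: 1 2,4-dihydroxyacetophenone; 2 (5R)-5-(l-menthyloxy)furan-2(5H)-one
Product: 3 (4R,5R)-4-(4-acetyl-3-hydroxyphenoxy)-5-(l-menthyloxy)dihydrofuran-2(3H)-one (trans)
Conditions: Cs2CO3 (0.1 equiv), 1 (1.3 equiv), MeCN, 0 °C → rt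
Reagents that add atoms: none
Why: Base-catalysed oxa-Michael addition: only the more acidic, non-chelated C4 hydroxyl of 1 is ionised, and its phenoxide adds to C4 of 2 anti to the C5 menthyloxy group, setting the (4R) centre (the future C2) trans to the acetal substituent; 3 is purified here, while any stereochemical leak is still a separable diastereomer.

Step 2
Reactants: 3
Product: 4 (3aR,8bR)-7-acetyl-6-hydroxy-3a,8b-dihydrofuro[3,2-b][1]benzofuran-2(3H)-one (cis-fused lactone; benzofuran numbering 2R,3R)
Conditions: BF3·OEt2 (3 equiv), CH2Cl2, −40 → 0 °C; aq. NaHCO3 quench at −40 °C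
Reagents that add atoms: none
Why: BF3 ionises the acylal carbon of 3 (the future C3) with loss of the menthyloxy group, giving an acyloxocarbenium ion that is attacked by the aryl carbon para to the free phenol and ortho to the ether oxygen (the future C3a); rearomatisation gives 4. The closest known reaction types are the acid-promoted Friedel–Crafts cyclisation of aryloxyacetaldehyde acetals to benzofurans and the Friedel–Crafts arylation of γ-alkoxybutyrolactones by electron-rich arenes. Ring B closes in a 5-exo-trig mode, the C=O+ bond lying outside the new ring. The new stereocentre C3 is controlled by C2 from step 1: a five–five fusion can only be cis, and because the cation is planar the acetal configuration of 3 plays no part. If the acylal ionises at its other C–O bond (ring opening), the same C3–C3a bond forms and the tethered carboxyl group closes on the benzylic carbon to the same cis lactone. Regioselectivity for C3a over C7 rests on para activation by the C6 hydroxyl and on the crowding of C7 between two oxygens. Selectivity against aromatisation (re-ionisation of the benzylic lactone and loss of the C2 proton) rests on a short, cold exposure, on the hydrogen bond from the C6 hydroxyl to the acetyl group, which tempers its donor strength, and on internal return of the tethered carboxylate.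

Step 3
Reactants: 4
Product: 5 (3aR,8bR)-6-(triisopropylsilyloxy)-7-[1-(triisopropylsilyloxy)ethenyl]-3a,8b-dihydrofuro[3,2-b][1]benzofuran-2(3H)-one
Conditions: iPr3SiOTf (2.3 equiv), Et3N (4 equiv), CH2Cl2, −78 → 0 °C
Reagents that add atoms: triisopropylsilyl trifluoromethanesulfonate, CC(C)[Si](OS(=O)(=O)C(F)(F)F)(C(C)C)C(C)C
Why: Silyl triflate/amine silylation: the phenol is O-silylated and the aryl methyl ketone undergoes soft enolisation to its silyl enol ether in the same operation, whereas the lactone enolises far more slowly; both masks tolerate base and hydride, and no acid touches the benzylic lactone.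

Step 4
Reactants: 5
Product: 8 (3aR,8bR)-3-methylidene-6-(triisopropylsilyloxy)-7-[1-(triisopropylsilyloxy)ethenyl]-3a,8b-dihydrofuro[3,2-b][1]benzofuran-2(3H)-one, via Mannich base 6 (not isolated), via trimethylammonium iodide 7 (not isolated)
Conditions: LiN(iPr)2 (1.1 equiv), THF, −78 °C; Me2N=CH2+ I− (1.2 equiv), −78 → 0 °C; then MeI, CH2Cl2, rt; then aq. NaHCO3, rt
Reagents that add atoms: N,N-dimethylmethyleneiminium iodide (Eschenmoser's salt), C=[N+](C)C.[I-]
Why: Lactone α-methylenation by the Mannich route: the lithium enolate is aminomethylated on the convex face far faster than the hindered silyl enol ether can react, and quaternisation followed by mild-base elimination gives the exocyclic alkene; the β-aryloxy enolate is expected to hold at −78 °C as chroman-4-one enolates do, and the centre created in 6 is destroyed on elimination.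

Step 5
Reactants: 8
Product: 9 (2R,3R)-2-(3-hydroxyprop-1-en-2-yl)-6-(triisopropylsilyloxy)-5-[1-(triisopropylsilyloxy)ethenyl]-2,3-dihydro-1-benzofuran-3-ol
Conditions: iBu2AlH (4 equiv), CH2Cl2, −78 → −20 °C; aq. KNaC4H4O6 work-up
Reagents that add atoms: none
Why: Aluminium hydride 1,2-reduction of the α-methylene lactone through lactol and enal to the allylic 1,4-diol; the silyl enol ether and the aryl silyl ether are inert, and no stereocentre is touched.

Step 6
Reactants: 9
Product: 10 2-[(2R,3R)-3-hydroxy-6-(triisopropylsilyloxy)-5-[1-(triisopropylsilyloxy)ethenyl]-2,3-dihydro-1-benzofuran-2-yl]prop-2-en-1-yl acetate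
Conditions: Ac2O (1.1 equiv), pyridine, CH2Cl2, −20 → 0 °C
Reagents that add atoms: acetic anhydride, CC(=O)OC(C)=O
Why: Selective acetylation: the unhindered primary allylic hydroxyl reacts well before the secondary benzylic hydroxyl, which is flanked by the arene and the cis C2 substituent.

Step 7
Reactants: 10; 11 angelic acid, (2Z)-2-methylbut-2-enoic acid
Product: 13 (2R,3R)-2-[3-(acetyloxy)prop-1-en-2-yl]-6-(triisopropylsilyloxy)-5-[1-(triisopropylsilyloxy)ethenyl]-2,3-dihydro-1-benzofuran-3-yl (2Z)-2-methylbut-2-enoate, via mixed anhydride 12 (not isolated)
Conditions: 11, 2,4,6-Cl3C6H2COCl, Et3N, toluene, rt; then 10, 75 °C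
Reagents that add atoms: none
Why: Yamaguchi-type mixed-anhydride esterification run thermally without a nucleophilic catalyst: the alcohol attacks the unhindered angeloyl carbonyl of 12, and the absence of 4-dimethylaminopyridine and of strong base keeps the Z geometry; acylation at oxygen leaves C3 untouched.

Step 8
Reactants: 13
Product: 14 (2R,3R)-5-acetyl-2-[3-(acetyloxy)prop-1-en-2-yl]-6-hydroxy-2,3-dihydro-1-benzofuran-3-yl (2Z)-2-methylbut-2-enoate
Conditions: Bu4NF (2.5 equiv), AcOH (2.5 equiv), THF, 0 °C
Reagents that add atoms: none
Why: Fluoride-mediated desilylation: both Si–O bonds are cleaved, the enol ether giving the methyl ketone on protonation; acetic acid buffers the medium so the C6 oxygen appears as the hydrogen-bonded phenol and not as a phenoxide, which protects the benzylic angelate and the allylic acetate.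

## Compound list

1 | 2,4-dihydroxyacetophenone | CC(=O)c1ccc(O)cc1O | starting material
2 | (5R)-5-{[(1R,2S,5R)-5-methyl-2-(propan-2-yl)cyclohexyl]oxy}furan-2(5H)-one | O=C1C=C[C@H](O[C@@H]2C[C@H](C)CC[C@H]2C(C)C)O1 | starting material
3 | (4R,5R)-4-(4-acetyl-3-hydroxyphenoxy)-5-{[(1R,2S,5R)-5-methyl-2-(propan-2-yl)cyclohexyl]oxy}dihydrofuran-2(3H)-one (trans) | O=C1C[C@@H](Oc2ccc(C(C)=O)c(O)c2)[C@H](O[C@@H]2C[C@H](C)CC[C@H]2C(C)C)O1 | intermediate
4 | (3aR,8bR)-7-acetyl-6-hydroxy-3a,8b-dihydrofuro[3,2-b][1]benzofuran-2(3H)-one (cis-fused) | O=C1C[C@H]2Oc3cc(O)c(C(C)=O)cc3[C@H]2O1 | intermediate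
5 | (3aR,8bR)-6-(triisopropylsilyloxy)-7-[1-(triisopropylsilyloxy)ethenyl]-3a,8b-dihydrofuro[3,2-b][1]benzofuran-2(3H)-one | O=C1C[C@H]2Oc3cc(O[Si](C(C)C)(C(C)C)C(C)C)c(C(=C)O[Si](C(C)C)(C(C)C)C(C)C)cc3[C@H]2O1 | intermediate
6 | (3R,3aR,8bR)-3-[(dimethylamino)methyl] derivative of 5 (Mannich base; exo epimer expected, centre lost later) | O=C1[C@H](CN(C)C)[C@H]2Oc3cc(O[Si](C(C)C)(C(C)C)C(C)C)c(C(=C)O[Si](C(C)C)(C(C)C)C(C)C)cc3[C@H]2O1 | intermediate
7 | N,N,N-trimethylammoniomethyl iodide derived from 6 | O=C1[C@H](C[N+](C)(C)C)[C@H]2Oc3cc(O[Si](C(C)C)(C(C)C)C(C)C)c(C(=C)O[Si](C(C)C)(C(C)C)C(C)C)cc3[C@H]2O1.[I-] | intermediate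
8 | (3aR,8bR)-3-methylidene-6-(triisopropylsilyloxy)-7-[1-(triisopropylsilyloxy)ethenyl]-3a,8b-dihydrofuro[3,2-b][1]benzofuran-2(3H)-one | O=C1C(=C)[C@H]2Oc3cc(O[Si](C(C)C)(C(C)C)C(C)C)c(C(=C)O[Si](C(C)C)(C(C)C)C(C)C)cc3[C@H]2O1 | intermediate
9 | (2R,3R)-2-(3-hydroxyprop-1-en-2-yl)-6-(triisopropylsilyloxy)-5-[1-(triisopropylsilyloxy)ethenyl]-2,3-dihydro-1-benzofuran-3-ol | C=C(CO)[C@H]1Oc2cc(O[Si](C(C)C)(C(C)C)C(C)C)c(C(=C)O[Si](C(C)C)(C(C)C)C(C)C)cc2[C@H]1O | intermediate
10 | 2-[(2R,3R)-3-hydroxy-6-(triisopropylsilyloxy)-5-[1-(triisopropylsilyloxy)ethenyl]-2,3-dihydro-1-benzofuran-2-yl]prop-2-en-1-yl acetate | C=C(COC(C)=O)[C@H]1Oc2cc(O[Si](C(C)C)(C(C)C)C(C)C)c(C(=C)O[Si](C(C)C)(C(C)C)C(C)C)cc2[C@H]1O | intermediate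
11 | angelic acid, (2Z)-2-methylbut-2-enoic acid | C/C=C(/C)C(=O)O | starting material
12 | (2Z)-2-methylbut-2-enoic 2,4,6-trichlorobenzoic anhydride | C/C=C(/C)C(=O)OC(=O)c1c(Cl)cc(Cl)cc1Cl | intermediate
13 | (2R,3R)-2-[3-(acetyloxy)prop-1-en-2-yl]-6-(triisopropylsilyloxy)-5-[1-(triisopropylsilyloxy)ethenyl]-2,3-dihydro-1-benzofuran-3-yl (2Z)-2-methylbut-2-enoate | C=C(COC(C)=O)[C@H]1Oc2cc(O[Si](C(C)C)(C(C)C)C(C)C)c(C(=C)O[Si](C(C)C)(C(C)C)C(C)C)cc2[C@H]1OC(=O)/C(C)=C\C | intermediate
14 | (2R,3R)-5-acetyl-2-[3-(acetyloxy)prop-1-en-2-yl]-6-hydroxy-2,3-dihydro-1-benzofuran-3-yl (2Z)-2-methylbut-2-enoate | C=C(COC(C)=O)[C@H]1Oc2cc(O)c(C(C)=O)cc2[C@H]1OC(=O)/C(C)=C\C | target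

## Step count and risks

Total step count: 8. Longest linear sequence: 8 steps (from 1 and 2 to 14); angelic acid 11 enters in step 7.

**Step 2 (key step).** The most likely failure is over-ionisation: the benzylic lactone C–O bond of 4 re-ionises under the Lewis acid and the cation loses the C2 proton, giving an aromatic benzofuran and erasing both stereocentres. The cation may also lose that proton before it cyclises, or BF3 may be held by the chelating hydroxy ketone so that ionisation is slow. Fallback, from 3 back to 4: the auxiliary is exchanged for a leaving group that departs without acid. Aqueous trifluoroacetic acid should hydrolyse the acetal to (4R)-4-(4-acetyl-3-hydroxyphenoxy)-5-hydroxydihydrofuran-2(3H)-one F1. SOCl2 with a trace of DMF should convert this pseudo-acid into (4R)-4-(4-acetyl-3-hydroxyphenoxy)-5-chlorodihydrofuran-2(3H)-one F2. AgOSO2CF3 with 2,6-di-tert-butyl-4-methylpyridine in CH2Cl2 at −78 °C should then abstract chloride, and the same cation should close to 4 in a buffered medium in which the product never meets a strong acid.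

**Step 4.** Two processes threaten it: β-elimination of the aryloxide from the lactone enolate (opening of ring B), and aminomethylation of the silyl enol ether by excess iminium salt. Fallback, from 5 back to 8: condensation with tert-butoxybis(dimethylamino)methane (Bredereck's reagent) in toluene at 60–70 °C should give (3E,3aR,8bR)-3-[(dimethylamino)methylidene]-6-(triisopropylsilyloxy)-7-[1-(triisopropylsilyloxy)ethenyl]-3a,8b-dihydrofuro[3,2-b][1]benzofuran-2(3H)-one F3, with neither a lithium enolate nor an iminium salt present. iBu2AlH (1.2 equiv, THF, −78 °C) should deliver hydride to the aminomethylene carbon, and loss of dimethylamine on work-up should give 8.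

**Step 1.** The 4-acylphenoxide is a weak nucleophile and a good leaving group, so the conjugate addition may stall at an unfavourable equilibrium (retro-oxa-Michael). Base may also epimerise the acetal centre of 2, which would erode facial control and, after step 2, enantiomeric purity.

**Step 7.** The angeloyl unit may isomerise to tigloyl, and acylation of the hindered, ionisable benzylic alcohol may be incomplete at the temperature needed. Fallback, from 10 back to 13, building the Z alkene in place: esterification of 10 with 2-[bis(2,2,2-trifluoroethoxy)phosphoryl]propanoic acid (dicyclohexylcarbodiimide, cat. 4-dimethylaminopyridine) should give (2R,3R)-2-[3-(acetyloxy)prop-1-en-2-yl]-6-(triisopropylsilyloxy)-5-[1-(triisopropylsilyloxy)ethenyl]-2,3-dihydro-1-benzofuran-3-yl 2-[bis(2,2,2-trifluoroethoxy)phosphoryl]propanoate F4. KN(SiMe3)2 and 18-crown-6 in THF at −78 °C, then acetaldehyde, should give 13 by Z-selective Horner–Wadsworth–Emmons (Still–Gennari) olefination.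

## Further compounds

F1 | step 2 | (4R)-4-(4-acetyl-3-hydroxyphenoxy)-5-hydroxydihydrofuran-2(3H)-one (anomer mixture) | O=C1C[C@@H](Oc2ccc(C(C)=O)c(O)c2)C(O)O1
F2 | step 2 | (4R)-4-(4-acetyl-3-hydroxyphenoxy)-5-chlorodihydrofuran-2(3H)-one (anomer mixture) | O=C1C[C@@H](Oc2ccc(C(C)=O)c(O)c2)C(Cl)O1
F3 | step 4 | (3E,3aR,8bR)-3-[(dimethylamino)methylidene]-6-(triisopropylsilyloxy)-7-[1-(triisopropylsilyloxy)ethenyl]-3a,8b-dihydrofuro[3,2-b][1]benzofuran-2(3H)-one | O=C1/C(=C/N(C)C)[C@H]2Oc3cc(O[Si](C(C)C)(C(C)C)C(C)C)c(C(=C)O[Si](C(C)C)(C(C)C)C(C)C)cc3[C@H]2O1
F4 | step 7 | (2R,3R)-2-[3-(acetyloxy)prop-1-en-2-yl]-6-(triisopropylsilyloxy)-5-[1-(triisopropylsilyloxy)ethenyl]-2,3-dihydro-1-benzofuran-3-yl 2-[bis(2,2,2-trifluoroethoxy)phosphoryl]propanoate (phosphonate carbon unassigned) | C=C(COC(C)=O)[C@H]1Oc2cc(O[Si](C(C)C)(C(C)C)C(C)C)c(C(=C)O[Si](C(C)C)(C(C)C)C(C)C)cc2[C@H]1OC(=O)C(C)P(=O)(OCC(F)(F)F)OCC(F)(F)F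
A1 | alternative 1 | (2R,3R)-5-acetyl-3-(tert-butyldimethylsilyloxy)-2-[3-(tert-butyldimethylsilyloxy)prop-1-en-2-yl]-6-(trimethylsilyloxy)-2,3-dihydro-1-benzofuran | C=C(CO[Si](C)(C)C(C)(C)C)[C@H]1Oc2cc(O[Si](C)(C)C)c(C(C)=O)cc2[C@H]1O[Si](C)(C)C(C)(C)C
A2 | alternative 1 | (2R,3R)-5-[2,2-bis(trimethylsilyloxy)ethenyl]-3-(tert-butyldimethylsilyloxy)-2-[3-(tert-butyldimethylsilyloxy)prop-1-en-2-yl]-2,3-dihydrofuran | C=C(CO[Si](C)(C)C(C)(C)C)[C@H]1OC(C=C(O[Si](C)(C)C)O[Si](C)(C)C)=C[C@H]1O[Si](C)(C)C(C)(C)C
A3 | alternative 1 | but-3-yn-2-one | CC(=O)C#C
A4 | alternative 2 | cis-fused 7-bromo-3-(diethoxyphosphoryl)-6-(triisopropylsilyloxy)-3a,8b-dihydrofuro[3,2-b][1]benzofuran-2(3H)-one (ring fusion as in 4; phosphonate carbon unassigned) | C5(P(=O)(OCC)OCC)[C@H]1Oc2cc(O[Si](C(C)C)(C(C)C)C(C)C)c(Br)cc2[C@H]1OC5=O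
A5 | alternative 2 | (3R)-5-bromo-6-(triisopropylsilyloxy)-2,3-dihydro-1-benzofuran-3-yl 2-diazo-2-(diethoxyphosphoryl)acetate | CCOP(=O)(OCC)C(=[N+]=[N-])C(=O)O[C@H]1COc2cc(O[Si](C(C)C)(C(C)C)C(C)C)c(Br)cc21
A6 | alternative 3 | (2R,3R)-5-acetyl-2-(3-hydroxyprop-1-en-2-yl)-6-(4-methoxybenzyloxy)-2,3-dihydro-1-benzofuran-3-ol | C=C(CO)[C@H]1Oc2cc(OCc3ccc(OC)cc3)c(C(C)=O)cc2[C@H]1O
A7 | alternative 3 | (1R,2R)-1-[5-acetyl-2-fluoro-4-(4-methoxybenzyloxy)phenyl]-3-methylidenebutane-1,2,4-triol | C=C(CO)[C@@H](O)[C@H](O)c1cc(C(C)=O)c(OCc2ccc(OC)cc2)cc1F
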